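The runs are calculated with constants of no real substance, noise included.

**Hard floor.** The alpha flask cannot use up its left-handed substrate. Taking one partner per product, its partner is worth 30.0% of both substrates together, less than the 50.0% held as left-handed substrate, so at least 20.0% must stay. The asked flask is alpha followed further.

| setting | alpha | eta | flask |
|---|---|---|---|
| left-handed substrate | 1.5 M | 1.5 M | 1.5 M |
| right-handed substrate | 1.5 M | 1.5 M | 1.5 M |
| partner | 0.90 M | 1.8 M | 0.900 M |
| remark | the very flask that is asked about, followed so far | run made earlier |  |
| time |  |  | 20 min |

| run | time / min | left-handed substrate / % | left-handed product / % |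
|---|---|---|---|
| alpha | 1.50 | 37.7 | 11.4 |
| alpha | 3.00 | 37.3 | 13.3 |
| alpha | 5.00 | 33.6 | 15.3 |
| alpha | 6.00 | 37.4 | 13.9 |
| alpha | 8.00 | 36.6 | 13.6 |
| alpha | 10.0 | 37.6 | 15.6 |
| eta | 0.500 | 37.1 | 11.7 |
| eta | 1.50 | 29.3 | 19.6 |
| eta | 3.00 | 27.9 | 23.2 |
| eta | 4.00 | 27.2 | 20.9 |
| eta | 6.00 | 28.0 | 22.0 |
| eta | 8.00 | 28.4 | 22.8 |

(standard deviation of a reading: 1 percentage point)

- partner is single-handed; left-handed substrate and right-handed substrate are mirror images of each other, charged as a racemate, each of them at the stated concentration
- the reaction counts as stopped when no species that holds the left-handed substrate and right-handed substrate together changes by six tenths of a point or more over the second half of the time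
- the handed part of partner does not stay in what it makes, so the products of the two hands are mirror images too

- at 20 min, what has stopped the reaction, if anything has (forward and back rates have come level / the partner has run out first / all of the left-handed substrate has reacted / it is still moving)
- part of the left-handed substrate and right-handed substrate together gone at 20 min
- the left-handed product standing at 20 min, as a percentage of the left-handed substrate and right-handed substrate together charged

**Fast rung.** The eta flask shows 11.7% left-handed product at 0.500 min and 19.6% at 1.50 min. The alpha flask, with less partner, has 11.4% at 1.50 min.

**Slow rung.** From 3.00 min to 10.0 min, alpha's product stays between 13.3% and 15.6%, with a scatter of 1 percentage point. The asked 20 min is twice that last reading, so the flask should look as it does on this plateau.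

**Carried number.** Take the product per partner: the left-handed product on the plateau, averaged over the last three readings, per partner charged, both in the same units. Alpha gives 0.479. Eta gives 0.365, which is lower. My own reckoning takes partner as the limiting reagent, though a balance would also read flat. That estimates 14.4% product in the flask, with conversion expected between that figure and 30.0%.

The forecast differs on the stop, which it gives as "forward and back rates have come level", with 27% conversion and 13.7% product, since “alpha's plateau is equilibrium”.

The flask gives: the partner has run out first, 20.8% conversion, 14.6% product.

    partner + left-handed substrate → left-handed product (k = 0.00984 M⁻¹ s⁻¹)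
    partner → decomposed reagent (k = 0.00113 s⁻¹)
    2 partner → self-condensation product (k = 0.00866 M⁻¹ s⁻¹)
    partner + right-handed substrate → right-handed product (k = 0.00377 M⁻¹ s⁻¹)

**Spent partner.** At 20.0 min the flask holds 0% of its partner and 71% of its left-handed substrate. With partner held up, conversion reaches 99.1% against 20.8%, so the stop comes from the depletion of partner. The flask's product per partner is 0.486, beside the 0.479 read earlier. Carrying eta's 0.365 to the neighbour flask with 2.2 M partner gives 26.8% product. That neighbour stands at 25.0%, a product per partner of 0.342, lower still.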